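**Retrosynthetic overview**

- The last bond made is aryl C6–CH2 of the bridge: the chromene phenol (ring A/B half, C6–H is its only free ring carbon) adds to a 2‑methylene‑1,3‑dione released from the aminomethyl trione (ring C half).
- Ring C: the quaternary carbon is set by asymmetric dearomative geranylation of a Mannich base of methylphloracetophenone; the CH2NMe2 group blocks the free ring carbon and later becomes the bridge.
- Ring B (O1, C2(CH3)2, C3H=C4H, C4a, C8a) is not closed as a six‑membered ring: it arises from the five‑membered ring of a 2,2‑dimethylbenzofuran‑3(2H)‑one (O1, C2(CH3)2, C3=O, C3a, C7a) by insertion of one carbon next to the ketone, followed by conversion of the ketone into the C3=C4 alkene.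
- Enabling feature: C2 is quaternary and bonded to O1, so the C3 ketone cannot enolise and only C3a or C2 can migrate; the target alkene C3=C4 lies exactly between the ketone carbon and the inserted carbon, which the silicon of the diazo reagent marks for Peterson elimination.
- Ring order: ring A (bought) → five‑membered O‑ring (Friedel–Crafts acylation/O‑alkylation, site fixed by a para tosylate) → ring B by expansion; ring C by dearomatisation; union last.

Key step: step 3

Assumption: the sense of induction of the (S,S) Trost ligand in step 6 is assigned by analogy with alkylations of prochiral cyclic enolates; if it favours the antipode, the (R,R) ligand is used and nothing else changes.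

**Step 1**
Reactants: 1 1-(2,4,6-trihydroxyphenyl)butan-1-one
Product: 2 4-butanoyl-3,5-dihydroxyphenyl 4-methylbenzenesulfonate
Conditions: TsCl (1.05 equiv), Et3N (1.1 equiv), THF, −10 to 0 °C
Reagents that add atoms: 4-methylbenzenesulfonyl chloride, Cc1ccc(cc1)S(=O)(=O)Cl
Why: Selective O‑sulfonylation of the para hydroxyl, which is the most acidic and the only one not hydrogen‑bonded to the ketone; the tosylate leaves the two remaining hydroxyls and the two free ring carbons equivalent and survives Lewis acid.

**Step 2**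
Reactants: 2 4-butanoyl-3,5-dihydroxyphenyl 4-methylbenzenesulfonate
Product: 4 7-butanoyl-6-hydroxy-2,2-dimethyl-3-oxo-2,3-dihydro-1-benzofuran-4-yl 4-methylbenzenesulfonate, via bromo ketone 3 (not isolated)
Conditions: 2-bromo-2-methylpropanoyl bromide (1.2 equiv), AlCl3 (3.5 equiv), CH2Cl2–PhNO2, 0 to 40 °C; aq. HCl; then NaOAc, EtOH, 78 °C
Reagents that add atoms: 2-bromo-2-methylpropanoyl bromide, CC(C)(Br)C(=O)Br
Why: Friedel–Crafts acylation at the ring carbon ortho and para to the two free hydroxyls, then intramolecular Williamson O‑alkylation (5‑exo‑tet at the tertiary alpha‑bromo ketone) by the only free ortho oxygen, the other being tosylated, so that O1 must end up next to the butanoyl‑bearing carbon.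

**Step 3**
Reactants: 4 7-butanoyl-6-hydroxy-2,2-dimethyl-3-oxo-2,3-dihydro-1-benzofuran-4-yl 4-methylbenzenesulfonate
Product: 7 8-butanoyl-7-hydroxy-2,2-dimethyl-2H-chromen-5-yl 4-methylbenzenesulfonate, via beta-ketosilane 5 (not isolated), via beta-hydroxysilane 6 (not isolated)
Conditions: TMSCHN2 (1.5 equiv), Sc(OTf)3 (10 mol%), CH2Cl2, −40 to 0 °C; then LiBH4, THF, −40 °C; then 1 M H2SO4, THF, rt
Reagents that add atoms: (trimethylsilyl)diazomethane, C[Si](C)(C)C=[N+]=[N-]
Why: Lewis‑acid‑promoted diazoalkane homologation of a ketone (Büchner–Curtius–Schlotterbeck/Tiffeneau–Demjanov type) is followed in the same flask by hydride reduction and Peterson elimination: Sc(OTf)3 activates the non‑enolisable C3 carbonyl of 4, TMSCHN2 adds, and loss of N2 drives a 1,2‑shift of the electron‑rich aryl carbon C3a onto the diazo carbon, which inserts that carbon and turns the five‑membered O1–C2–C3–C3a–C7a ring into the six‑membered pyranone ring of 5 (ring expansion by 1,2‑migration, not a new ring closure). LiBH4 then reduces the new dialkyl ketone and acid triggers Peterson elimination of the beta‑hydroxysilane 6, so that the C3=C4 alkene forms between the former carbonyl carbon and the silicon‑marked inserted carbon. The closest precedents are the Sc(OTf)3‑ or BF3‑mediated ring expansion of benzo‑fused cyclic ketones with TMSCHN2 and the acid‑induced Peterson olefination of beta‑hydroxysilanes. No stereocenter remains, because the two transient centers of 6 are destroyed in the elimination. The step needs chemoselectivity for the benzofuranone carbonyl over the butanoyl ketone, which is expected because the latter is flanked by two ortho substituents and held as a hydrogen‑bonded, then phenoxide‑conjugated, vinylogous acid; it does not need migration selectivity, since a shift of C2 instead of C3a would put silicon on C3 and the hydroxyl on C4 and the same elimination would give the same chromene 7.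

**Step 4**
Reactants: 7 8-butanoyl-7-hydroxy-2,2-dimethyl-2H-chromen-5-yl 4-methylbenzenesulfonate
Product: 8 1-(5,7-dihydroxy-2,2-dimethyl-2H-chromen-8-yl)butan-1-one
Conditions: KOH (4 equiv), MeOH–H2O, 60 °C; then aq. HCl to pH 4
Reagents that add atoms: none
Why: Saponification of an aryl sulfonate (hydroxide attack at sulfur) frees the second phenol; the chromene and the aryl ketone are stable to base.

**Step 5**
Reactants: 9 1-(2,4,6-trihydroxy-3-methylphenyl)ethan-1-one
Product: 10 1-{3-[(dimethylamino)methyl]-2,4,6-trihydroxy-5-methylphenyl}ethan-1-one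
Conditions: Eschenmoser's salt (1.05 equiv), Et3N (1.1 equiv), MeCN, 0 °C to rt
Reagents that add atoms: N,N-dimethylmethaniminium iodide, C[N+](C)=C.[I-]
Why: Mannich aminomethylation at the only unsubstituted ring carbon of the phloroglucinol, which installs the future bridge carbon and blocks that position for the next step.

**Step 6**
Reactants: 10 1-{3-[(dimethylamino)methyl]-2,4,6-trihydroxy-5-methylphenyl}ethan-1-one; 11 (2E)-3,7-dimethylocta-2,6-dien-1-yl acetate (geranyl acetate)
Product: 12 (4R)-2-acetyl-6-[(dimethylamino)methyl]-4-[(2E)-3,7-dimethylocta-2,6-dien-1-yl]-3,5-dihydroxy-4-methylcyclohexa-2,5-dien-1-one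
Conditions: Pd2(dba)3·CHCl3 (2.5 mol%), (S,S)-DACH-phenyl Trost ligand (7.5 mol%), CH2Cl2, 0 °C to rt
Reagents that add atoms: none
Why: Proposed new method: a Tsuji–Trost asymmetric allylic alkylation used as a dearomatisation, in which zerovalent palladium ionises geranyl acetate to a cationic pi‑geranyl complex held in the chiral pocket of the Trost ligand and the phenoxide of 10 (deprotonated by its own amine) attacks the unsubstituted allyl terminus through its methyl‑bearing ring carbon in an outer‑sphere step, which should give the linear E‑geranyl quaternary carbon, with the ligand pocket choosing the face of the planar nucleophile (R center) and the aminomethyl group removing the only ring C–H and making its own carbon the more hindered site; the closest known reactions are the palladium‑catalysed asymmetric allylic dearomatisation of naphthols, the Trost alkylation of prochiral cyclic 1,3‑dicarbonyl nucleophiles and the racemic palladium‑catalysed dearomative allylation of acylphloroglucinols.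

**Step 7**
Reactants: 8 1-(5,7-dihydroxy-2,2-dimethyl-2H-chromen-8-yl)butan-1-one; 12 (4R)-2-acetyl-6-[(dimethylamino)methyl]-4-[(2E)-3,7-dimethylocta-2,6-dien-1-yl]-3,5-dihydroxy-4-methylcyclohexa-2,5-dien-1-one
Product: 14 1-[6-({(3R)-5-acetyl-3-[(2E)-3,7-dimethylocta-2,6-dien-1-yl]-2,4-dihydroxy-3-methyl-6-oxocyclohexa-1,4-dien-1-yl}methyl)-5,7-dihydroxy-2,2-dimethyl-2H-chromen-8-yl]butan-1-one, via methylene trione 13 (not isolated)
Conditions: 8 (1.3 equiv), 1,4-dioxane, 85 °C, slow argon sweep
Reagents that add atoms: none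
Why: Thermal retro‑Mannich loss of dimethylamine gives the 2‑methylene‑1,3‑dione 13 (an ortho‑quinone methide equivalent), and Friedel–Crafts‑type Michael addition of the only free ring carbon of 8 (C6, between the two hydroxyls) forms the methylene bridge; the quaternary center has no alpha‑hydrogen and cannot epimerise.

**Compound list**

1 | 1-(2,4,6-trihydroxyphenyl)butan-1-one | CCCC(=O)c1c(O)cc(O)cc1O | starting material
2 | 4-butanoyl-3,5-dihydroxyphenyl 4-methylbenzenesulfonate | CCCC(=O)c1c(O)cc(OS(=O)(=O)c2ccc(C)cc2)cc1O | intermediate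
3 | 4-butanoyl-2-(2-bromo-2-methylpropanoyl)-3,5-dihydroxyphenyl 4-methylbenzenesulfonate | CCCC(=O)c1c(O)cc(OS(=O)(=O)c2ccc(C)cc2)c(C(=O)C(C)(C)Br)c1O | intermediate
4 | 7-butanoyl-6-hydroxy-2,2-dimethyl-3-oxo-2,3-dihydro-1-benzofuran-4-yl 4-methylbenzenesulfonate | CCCC(=O)c1c(O)cc(OS(=O)(=O)c2ccc(C)cc2)c2c1OC(C)(C)C2=O | intermediate
5 | 8-butanoyl-7-hydroxy-2,2-dimethyl-3-oxo-4-(trimethylsilyl)-3,4-dihydro-2H-chromen-5-yl 4-methylbenzenesulfonate (racemic) | CCCC(=O)c1c(O)cc(OS(=O)(=O)c2ccc(C)cc2)c2c1OC(C)(C)C(=O)C2[Si](C)(C)C | intermediate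
6 | 8-butanoyl-3,7-dihydroxy-2,2-dimethyl-4-(trimethylsilyl)-3,4-dihydro-2H-chromen-5-yl 4-methylbenzenesulfonate (mixture of diastereomers) | CCCC(=O)c1c(O)cc(OS(=O)(=O)c2ccc(C)cc2)c2c1OC(C)(C)C(O)C2[Si](C)(C)C | intermediate
7 | 8-butanoyl-7-hydroxy-2,2-dimethyl-2H-chromen-5-yl 4-methylbenzenesulfonate | CCCC(=O)c1c(O)cc(OS(=O)(=O)c2ccc(C)cc2)c2c1OC(C)(C)C=C2 | intermediate
8 | 1-(5,7-dihydroxy-2,2-dimethyl-2H-chromen-8-yl)butan-1-one | CCCC(=O)c1c(O)cc(O)c2c1OC(C)(C)C=C2 | intermediate
9 | 1-(2,4,6-trihydroxy-3-methylphenyl)ethan-1-one | CC(=O)c1c(O)cc(O)c(C)c1O | starting material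
10 | 1-{3-[(dimethylamino)methyl]-2,4,6-trihydroxy-5-methylphenyl}ethan-1-one | CC(=O)c1c(O)c(CN(C)C)c(O)c(C)c1O | intermediate
11 | (2E)-3,7-dimethylocta-2,6-dien-1-yl acetate (geranyl acetate) | CC(=O)OC/C=C(\C)CCC=C(C)C | starting material
12 | (4R)-2-acetyl-6-[(dimethylamino)methyl]-4-[(2E)-3,7-dimethylocta-2,6-dien-1-yl]-3,5-dihydroxy-4-methylcyclohexa-2,5-dien-1-one | CN(C)CC1=C(O)[C@@](C)(C/C=C(\C)CCC=C(C)C)C(O)=C(C(C)=O)C1=O | intermediate
13 | (6S)-4-acetyl-6-[(2E)-3,7-dimethylocta-2,6-dien-1-yl]-5-hydroxy-6-methyl-2-methylidenecyclohex-4-ene-1,3-dione (same spatial arrangement as 12; the descriptor changes only with the tautomer drawn) | C=C1C(=O)[C@@](C)(C/C=C(\C)CCC=C(C)C)C(O)=C(C(C)=O)C1=O | intermediate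
14 | 1-[6-({(3R)-5-acetyl-3-[(2E)-3,7-dimethylocta-2,6-dien-1-yl]-2,4-dihydroxy-3-methyl-6-oxocyclohexa-1,4-dien-1-yl}methyl)-5,7-dihydroxy-2,2-dimethyl-2H-chromen-8-yl]butan-1-one (CNP0152509.1) | CCCC(=O)c1c(O)c(CC2=C(O)[C@@](C)(C/C=C(\C)CCC=C(C)C)C(O)=C(C(C)=O)C2=O)c(O)c2c1OC(C)(C)C=C2 | target

Total step count: 7. Longest linear sequence: 5 steps (steps 1, 2, 3, 4 and 7); steps 5 and 6 form the second branch.

**Steps most likely to fail**

Step 6. The planar, strongly delocalised phenoxide may be discriminated poorly by the ligand pocket, so that the quaternary carbon forms with low enantiomeric purity. The fallback uses known chemistry and sets out from 10 and 11: achiral Tsuji–Trost dearomative allylation with Pd(PPh3)4 in THF should give racemic 2-acetyl-6-[(dimethylamino)methyl]-4-[(2E)-3,7-dimethylocta-2,6-dien-1-yl]-3,5-dihydroxy-4-methylcyclohexa-2,5-dien-1-one F1. The enantiomers are then separated by preparative chromatography on a chiral stationary phase, and the R enantiomer returns to the route as 12.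

Step 3. Addition of the diazoalkane to the hindered, electron‑rich carbonyl may be slow, and the silyl group may be lost before reduction (carbon‑to‑oxygen shift or protodesilylation), which would leave an alcohol that does not eliminate cleanly. The fallback keeps the ring expansion but changes its mechanism and sets out from 4.
- Wittig methylenation (Ph3P=CH2, THF, reflux) should give 7-butanoyl-6-hydroxy-2,2-dimethyl-3-methylidene-2,3-dihydro-1-benzofuran-4-yl 4-methylbenzenesulfonate F2.
- Hydroboration–oxidation (9-BBN, then NaBO3) should give the primary alcohol 7-butanoyl-6-hydroxy-3-(hydroxymethyl)-2,2-dimethyl-2,3-dihydro-1-benzofuran-4-yl 4-methylbenzenesulfonate F3.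
- Selective mesylation of the primary hydroxyl (MsCl, Et3N, −20 °C) should give {7-butanoyl-6-hydroxy-2,2-dimethyl-4-[(4-methylbenzenesulfonyl)oxy]-2,3-dihydro-1-benzofuran-3-yl}methyl methanesulfonate F4.
- Solvolysis of F4 in hexafluoroisopropanol with 2,6-lutidine at 50 °C should cause a 1,2‑aryl shift through a phenonium ion (Wagner–Meerwein ring expansion) and loss of the benzylic proton, which returns to the route at 7.

Step 2. The arene carries an acyl and a sulfonate group, so C‑acylation may stay incomplete while the acyl bromide is consumed by O‑acylation or by loss of HBr. The fallback builds the five‑membered ring in the reverse bond order and sets out from 2.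
- O‑Alkylation of one of the two equivalent hydroxyls with tert-butyl 2-bromo-2-methylpropanoate (Cs2CO3, DMF, 60 °C) should give tert-butyl 2-{2-butanoyl-3-hydroxy-5-[(4-methylbenzenesulfonyl)oxy]phenoxy}-2-methylpropanoate F5.
- Trifluoroacetic acid should cleave the ester to 2-{2-butanoyl-3-hydroxy-5-[(4-methylbenzenesulfonyl)oxy]phenoxy}-2-methylpropanoic acid F6.
- Intramolecular Friedel–Crafts acylation of F6 with trifluoroacetic anhydride at the carbon ortho to the ether oxygen returns to the route at 4.

**Further compounds**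

F1 | step 6 | racemic 2-acetyl-6-[(dimethylamino)methyl]-4-[(2E)-3,7-dimethylocta-2,6-dien-1-yl]-3,5-dihydroxy-4-methylcyclohexa-2,5-dien-1-one | CN(C)CC1=C(O)C(C)(C/C=C(\C)CCC=C(C)C)C(O)=C(C(C)=O)C1=O
F2 | step 3 | 7-butanoyl-6-hydroxy-2,2-dimethyl-3-methylidene-2,3-dihydro-1-benzofuran-4-yl 4-methylbenzenesulfonate | CCCC(=O)c1c(O)cc(OS(=O)(=O)c2ccc(C)cc2)c2c1OC(C)(C)C2=C
F3 | step 3 | 7-butanoyl-6-hydroxy-3-(hydroxymethyl)-2,2-dimethyl-2,3-dihydro-1-benzofuran-4-yl 4-methylbenzenesulfonate (racemic) | CCCC(=O)c1c(O)cc(OS(=O)(=O)c2ccc(C)cc2)c2c1OC(C)(C)C2CO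
F4 | step 3 | {7-butanoyl-6-hydroxy-2,2-dimethyl-4-[(4-methylbenzenesulfonyl)oxy]-2,3-dihydro-1-benzofuran-3-yl}methyl methanesulfonate (racemic) | CCCC(=O)c1c(O)cc(OS(=O)(=O)c2ccc(C)cc2)c2c1OC(C)(C)C2COS(C)(=O)=O
F5 | step 2 | tert-butyl 2-{2-butanoyl-3-hydroxy-5-[(4-methylbenzenesulfonyl)oxy]phenoxy}-2-methylpropanoate | CCCC(=O)c1c(O)cc(OS(=O)(=O)c2ccc(C)cc2)cc1OC(C)(C)C(=O)OC(C)(C)C
F6 | step 2 | 2-{2-butanoyl-3-hydroxy-5-[(4-methylbenzenesulfonyl)oxy]phenoxy}-2-methylpropanoic acid | CCCC(=O)c1c(O)cc(OS(=O)(=O)c2ccc(C)cc2)cc1OC(C)(C)C(=O)O
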